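The data are simulated for an exercise, noise included.

Of the two substrates charged, 82.2 % is left in the dawn run at 20.0 min and 85.8 % in the summer run, although summer holds 4.00 times the substrate. The share used per minute therefore changes little with substrate, roughly the pattern of a pseudo-first-order step.

the same everywhere: catalyst 7.5 mM
- dawn: left-handed substrate 0.15 M; right-handed substrate 0.15 M; solid reagent 0.90 M; added ligand 16 mM; run made earlier
- summer: left-handed substrate 0.60 M; right-handed substrate 0.60 M; solid reagent 0.90 M; added ligand 16 mM; run made earlier
- winter: left-handed substrate 0.30 M; right-handed substrate 0.30 M; solid reagent 0.90 M; added ligand 32 mM; run made earlier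
- flask: left-handed substrate 0.30 M; right-handed substrate 0.30 M; solid reagent 0.900 M; added ligand 16 mM; time 15 min

| run | time / min | left-handed product / % | right-handed product / % |
|---|---|---|---|
| dawn | 1.00 | 0 | 0.6 |
| dawn | 3.00 | 1.5 | 1.1 |
| dawn | 5.00 | 2.6 | 1.2 |
| dawn | 8.00 | 4.9 | 2.6 |
| dawn | 10.0 | 6.1 | 2.6 |
| dawn | 15.0 | 8.6 | 4.7 |
| dawn | 20.0 | 11.9 | 5.9 |
| summer | 1.00 | 0.7 | 0.4 |
| summer | 3.00 | 1.6 | 0.5 |
| summer | 5.00 | 2.0 | 1.6 |
| summer | 8.00 | 3.4 | 0.7 |
| summer | 10.0 | 4.5 | 2.4 |
| summer | 15.0 | 6.2 | 3.4 |
| summer | 20.0 | 9.8 | 4.4 |
| winter | 4.00 | 1.5 | 0.4 |
| winter | 8.00 | 3.2 | 1.6 |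
| winter | 10.0 | 4.6 | 2.4 |
| winter | 15.0 | 5.9 | 3.3 |
| winter | 20.0 | 7.5 | 3.9 |

(readings scatter by 0.5 percentage points)

- catalyst is single-handed; left-handed substrate and right-handed substrate are mirror images of each other, charged as a racemate, each of them at the stated concentration
- solid, in amounts per volume of the solution: solid reagent
- what may be going on: catalyst + added ligand <-> idle complex; partner + catalyst + right-handed substrate -> catalyst + right-handed product; partner + catalyst + left-handed substrate -> catalyst + left-handed product; left-handed substrate <-> right-handed substrate; solid reagent <-> partner; 2 partner -> homo dimer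
- at the start none of the solid reagent is in solution
- an excess is the difference of the two amounts in percent of their sum
- an excess is below zero if the other one leads

- excess of left-handed product over right-handed product in the product at 50 s
- excess of left-handed product over right-handed product in the product at 15 min
- part of the left-handed substrate and right-handed substrate charged together that has reacted at 15 min

The flask has the substrate of the winter run, but winter holds twice the added ligand. The substrate of the flask lies midway by ratio between dawn and summer, so the geometric mean of their conversions, 15.9 % at 20.0 min, can stand for it. Winter reads 11.4 % at that time, so the extra ligand costs a factor of 1.39, which is less than the doubling.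

If the rate is taken as proportional to one over a fixed amount plus the added ligand charged, that factor gives the fixed amount, here called the ligand scale: 24.5 mM, as a reading. It is a rule of thumb read from the rates, not the point at which free catalyst and idle complex stand equal. The curves run nearly straight, so my reckoning for the flask is 11.9 % reacted at 15 min. The pooled excess at 20.0 min is 34.6 %, which I keep for both asked times.

The forecast says 34.5 %, 32.5 % and 11.5 %, a little lower on conversion than my reckoning, with the excess sinking slightly. It reads winter as “showing moderate ligand inhibition”.

    catalyst + added ligand ⇌ idle complex (K = 80.0 M⁻¹, k = 0.760 M⁻¹ s⁻¹)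
    partner + catalyst + right-handed substrate → catalyst + right-handed product (k = 1.30 M⁻² s⁻¹)
    partner + catalyst + left-handed substrate → catalyst + left-handed product (k = 2.70 M⁻² s⁻¹)
    left-handed substrate ⇌ right-handed substrate (k = 0.0890 s⁻¹)
    solid reagent ⇌ partner, rate k5*(cs5 - [partner]) while solid is left; crystals form when [partner] > cs5 (solubility = 0.160 M, k = 0.00150 s⁻¹)
    2 partner → homo dimer (k = 0.140 M⁻¹ s⁻¹)

The flask gives 35.0 %, 35.0 % and 12.3 %, with idle complex holding 49.6 % of the catalyst at 15.0 min. Moved by the ligand scale to winter's ligand, the flask's conversion becomes 8.85 %, beside 9.20 % read in winter at 15.0 min. In a neighbour with 0.064 M of added ligand, the ligand scale gives a factor of 0.458 and so 5.65 % reacted. The computed neighbour gives 5.26 %.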